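The route rests on cutting the trisubstituted ring olefin C7=C8 (daucane numbering: the CH= and C(CH3)= carbons of the seven-membered ring), which lies between the two allylic oxygenated carbons C6 and C9. Ring-closing olefin metathesis joins a vinyl carbinol ester arm on C5 and an isopropenyl carbinol arm on C1 of a fully substituted cyclopentane and gives the target in one operation, with no protecting group left. The cyclopentane comes from (S)-terpinen-4-ol, whose isopropyl carbinol becomes C4: ozonolysis and aldol ring contraction turn the cyclohexene into a cyclopentenecarbaldehyde (C5, C6), the ring methyl becomes C10 through a boron aldol with methacrolein (C9, C8), and a cuprate installs the angular methyl.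

Key step: step 12

Locants: daucane numbering of the target is kept for all intermediates (C1 quaternary methyl carbon, C2, C3, C4 isopropyl carbinol, C5 ring-fusion CH, C6 ester carbon, C7=C8 olefin, C9 carbinol, C10 methylene, C15 angular methyl).
Assumption: (S)-(+)-terpinen-4-ol is used in high enantiomeric purity; any antipode carried along would appear as a separable diastereomer once C9 is set in step 3.

Step 1
Reactants: 1 (S)-(+)-terpinen-4-ol
Product: 2 (S)-1-isopropyl-1-(4-methoxybenzyloxy)-4-methylcyclohex-3-ene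
Conditions: KH, 4-methoxybenzyl chloride, n-Bu4NI (cat.), THF, 0 °C → 50 °C
Reagents that add atoms: 4-methoxybenzyl chloride, COc1ccc(CCl)cc1
Why: Williamson etherification of the tertiary potassium alkoxide with the benzylic chloride (iodide catalysis) should leave the stereocenter untouched and gives an ether that survives the steps up to the enal chemistry and is removable oxidatively under neutral conditions.

Step 2
Reactants: 2 PMB ether of terpinen-4-ol
Product: 5 (S)-5-isopropyl-7,7-dimethoxy-5-(4-methoxybenzyloxy)heptan-2-one, via methoxy hydroperoxide aldehyde 3 (not isolated), via methoxy hydroperoxide acetal 4 (not isolated)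
Conditions: O3, CH2Cl2/MeOH (5:1), −78 °C (Sudan red 7B end point); TsOH·H2O (cat.), −78 °C → rt; NaHCO3; Me2S, rt
Reagents that add atoms: ozone, O=[O+][O-]; methanol, CO
Why: Criegee ozonolysis in methanol places the carbonyl oxide on the more substituted carbon (trapped as the α-methoxy hydroperoxide) and the aldehyde at the other terminus, which TsOH/MeOH acetalizes before Me2S reduces the peroxide to the methyl ketone (terminus-differentiating ozonolysis), the trisubstituted olefin reacting far faster than the anisyl ring.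

Step 3
Reactants: 5 keto acetal; 6 methacrolein
Product: 9 (3R,8S)-3-hydroxy-8-isopropyl-10,10-dimethoxy-8-(4-methoxybenzyloxy)-2-methyldec-1-en-5-one, via enol borinate 7 (not isolated), via boron aldolate 8 (not isolated)
Conditions: (−)-Ipc2BCl, Et3N, Et2O, 0 °C; methacrolein, −78 → −20 °C; then MeOH, pH 7 buffer, 30% H2O2, 0 °C → rt
Reagents that add atoms: none
Why: In this Paterson boron aldol reaction Ipc2BCl/Et3N enolizes the methyl ketone on the methyl side and the chiral enol borinate should add to the Re face of methacrolein under reagent control (the sense expected for methyl ketones with the (−)-reagent), setting C9 as R without influence from the remote C4 center.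

Step 4
Reactants: 9 aldol adduct
Product: 10 (3R,8S)-3-(tert-butyldimethylsilyloxy)-8-isopropyl-10,10-dimethoxy-8-(4-methoxybenzyloxy)-2-methyldec-1-en-5-one
Conditions: TBSCl, imidazole, DMAP (cat.), DMF, rt
Reagents that add atoms: tert-butyldimethylsilyl chloride, CC(C)(C)[Si](C)(C)Cl
Why: Silylation of the secondary allylic alcohol under non-acidic conditions masks the C9 hydroxyl against retro-aldol cleavage and dehydration in the following steps and leaves the acetal intact.

Step 5
Reactants: 10 silyl ether
Product: 12 (5R)-2-[(2R)-2-(tert-butyldimethylsilyloxy)-3-methylbut-3-enyl]-5-isopropyl-5-(4-methoxybenzyloxy)cyclopent-1-ene-1-carbaldehyde, via keto aldehyde 11 (not isolated)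
Conditions: PPTS, acetone/H2O, 45 °C; then piperidine, AcOH (0.3 equiv each), toluene, 4 Å MS, rt → 50 °C
Reagents that add atoms: water, O
Why: Mild acid hydrolysis frees the aldehyde, whose piperidine enamine should add to the ketone in a 5-(enolexo)-exo-trig intramolecular aldol reaction and dehydrate to the tetrasubstituted enal (aldol condensation as used for limonene-derived keto aldehydes), the aldehyde forming its enamine much faster than the ketone so that the acylcyclopentene regioisomer stays minor.

Step 6
Reactants: 12 enal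
Product: 14 (1R,2R,5R)-2-[(2R)-2-(tert-butyldimethylsilyloxy)-3-methylbut-3-enyl]-5-isopropyl-5-(4-methoxybenzyloxy)-2-methylcyclopentane-1-carbaldehyde, via silyl enol ether 13 (not isolated)
Conditions: Me2CuLi (from MeLi and CuI, 3 equiv), TMSCl, THF, −78 → −20 °C; then K2CO3, MeOH, 0 °C → rt
Reagents that add atoms: lithium dimethylcuprate, [Li+].C[Cu-]C
Why: TMSCl-accelerated conjugate addition of the Gilman cuprate should create the quaternary C1 with methyl entering on the ring face of the C4 ether oxygen and away from the larger isopropyl group (1,3-induction across C5), and base methanolysis of the silyl enol ether equilibrates C5 so that the formyl group sits trans to both the isopropyl group and the C10 side chain.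

Step 7
Reactants: 14 aldehyde
Product: 15 (1R,2R,5R)-2-[(2R)-2-(tert-butyldimethylsilyloxy)-3-methylbut-3-enyl]-5-hydroxy-5-isopropyl-2-methylcyclopentane-1-carbaldehyde
Conditions: DDQ, CH2Cl2/pH 7 buffer (10:1), 0 °C → rt
Reagents that add atoms: none
Why: Oxidative PMB cleavage (benzylic hydride abstraction by DDQ and hydrolysis of the oxocarbenium ion) should free the tertiary alcohol under buffered neutral conditions that spare the β-hydroxy aldehyde, the silyl ether and the olefin.

Step 8
Reactants: 15 hydroxy aldehyde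
Product: 16 (1S)-1-[(1S,2R,5R)-2-[(2R)-2-(tert-butyldimethylsilyloxy)-3-methylbut-3-enyl]-5-hydroxy-5-isopropyl-2-methylcyclopentyl]prop-2-en-1-ol
Conditions: CH2=CHMgBr (4 equiv), THF, −78 → −40 °C; aq. NH4Cl
Reagents that add atoms: vinylmagnesium bromide, C=C[Mg]Br
Why: In this chelation-controlled Grignard addition the first equivalent forms the C4 magnesium alkoxide, which binds the aldehyde oxygen in a cis-fused six-membered chelate, so that vinyl should attack the exposed face next to H5 and not the face covered by C1 and its methyl group, giving the 6S carbinol.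

Step 9
Reactants: 17 vanillic acid
Product: 19 4-(tert-butyldimethylsilyloxy)-3-methoxybenzoic acid, via bis-silyl derivative 18 (not isolated)
Conditions: TBSCl (2.5 equiv), imidazole, DMF, rt; then AcOH/THF/H2O, rt
Reagents that add atoms: tert-butyldimethylsilyl chloride, CC(C)(C)[Si](C)(C)Cl
Why: Both acidic hydroxyl groups are silylated and only the labile silyl ester is hydrolysed by aqueous acetic acid, which leaves the phenol protected for the esterification.

Step 10
Reactants: 16 diol; 19 silyl-protected vanillic acid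
Product: 21 (1S)-1-[(1S,2R,5R)-2-[(2R)-2-(tert-butyldimethylsilyloxy)-3-methylbut-3-enyl]-5-hydroxy-5-isopropyl-2-methylcyclopentyl]prop-2-enyl 4-(tert-butyldimethylsilyloxy)-3-methoxybenzoate, via mixed anhydride 20 (not isolated)
Conditions: 2,4,6-Cl3C6H2COCl, Et3N, THF, rt; then 16, DMAP, toluene, 50 °C
Reagents that add atoms: none
Why: Yamaguchi esterification through the mixed anhydride should acylate the secondary allylic C6 hydroxyl with retention of configuration, the tertiary C4 hydroxyl being too hindered to react.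

Step 11
Reactants: 21 bis-silyl ester
Product: 22 (1S)-1-[(1S,2R,5R)-5-hydroxy-2-[(2R)-2-hydroxy-3-methylbut-3-enyl]-5-isopropyl-2-methylcyclopentyl]prop-2-enyl 4-hydroxy-3-methoxybenzoate
Conditions: TBAF, AcOH (1:1), THF, 0 °C → rt
Reagents that add atoms: none
Why: Fluoride cleaves the alkyl and the aryl silyl ether, and acetic acid buffers the medium so that the aryl ester should be neither hydrolysed nor transposed.

Step 12
Reactants: 22 diene
Product: 23 (1R,4R,5S,6S,9R)-4,9-dihydroxydauc-7-en-6-yl 4-hydroxy-3-methoxybenzoate (target)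
Conditions: RuCl2(=CHPh)(H2IMes)(PCy3) (second-generation Grubbs catalyst, 10 mol %), 1,4-benzoquinone (20 mol %), toluene (0.002 M), 80 °C, Ar sparge
Reagents that add atoms: none
Why: The ruthenium benzylidene first exchanges with the monosubstituted vinyl group on C6, the resulting C7 alkylidene adds across the isopropenyl C8=CH2 bond in an intramolecular [2+2] step, and cycloreversion of the ruthenacyclobutane releases the cycloheptene with the new C7=C8 bond while loss of ethene drives the sequence. The closest known reaction type is ring-closing olefin metathesis to trisubstituted cycloheptenes of hydroazulene terpenoids with second-generation ruthenium carbenes. The one ring closed is the seven-membered carbocycle, formed by metathesis between the two arms held trans on C5 and C1 of the cyclopentane, so the trans ring fusion is already fixed in 22. No stereocenter is created, the allylic centers C6 and C9 are not touched, and the ring size forces the cis olefin. The step needs ring closure to win over cross-metathesis of the vinyl group and over ruthenium hydride isomerization of the allylic alcohol; high dilution, the short tether on a rigid ring, the free C9 allylic hydroxyl (which should accelerate closure onto the 1,1-disubstituted olefin) and benzoquinone as hydride scavenger should secure this.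

Compound list
1 | (S)-(+)-terpinen-4-ol, (S)-1-isopropyl-4-methylcyclohex-3-en-1-ol | CC1=CC[C@](O)(C(C)C)CC1 | starting material
2 | (S)-1-isopropyl-1-(4-methoxybenzyloxy)-4-methylcyclohex-3-ene | CC1=CC[C@](OCc2ccc(OC)cc2)(C(C)C)CC1 | intermediate
3 | (3S)-6-hydroperoxy-3-isopropyl-6-methoxy-3-(4-methoxybenzyloxy)heptanal (mixture at C6) | CC(OC)(OO)CC[C@@](OCc1ccc(OC)cc1)(C(C)C)CC=O | intermediate
4 | (5S)-2-hydroperoxy-5-isopropyl-2,7,7-trimethoxy-5-(4-methoxybenzyloxy)heptane (mixture at C2) | CC(OC)(OO)CC[C@@](OCc1ccc(OC)cc1)(C(C)C)CC(OC)OC | intermediate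
5 | (S)-5-isopropyl-7,7-dimethoxy-5-(4-methoxybenzyloxy)heptan-2-one | CC(=O)CC[C@@](OCc1ccc(OC)cc1)(C(C)C)CC(OC)OC | intermediate
6 | methacrolein | CC(=C)C=O | starting material
7 | diisopinocampheylboron enolate of 5 on the methyl side (Ipc groups derived from (+)-α-pinene) | C=C(CC[C@@](OCc1ccc(OC)cc1)(C(C)C)CC(OC)OC)OB([C@@H]1C[C@@H]2C[C@H]([C@H]1C)C2(C)C)[C@@H]1C[C@@H]2C[C@H]([C@H]1C)C2(C)C | intermediate
8 | diisopinocampheylboron aldolate of 9 (3R,8S) | C=C(C)[C@H](OB([C@@H]1C[C@@H]2C[C@H]([C@H]1C)C2(C)C)[C@@H]1C[C@@H]2C[C@H]([C@H]1C)C2(C)C)CC(=O)CC[C@@](OCc1ccc(OC)cc1)(C(C)C)CC(OC)OC | intermediate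
9 | (3R,8S)-3-hydroxy-8-isopropyl-10,10-dimethoxy-8-(4-methoxybenzyloxy)-2-methyldec-1-en-5-one | C=C(C)[C@H](O)CC(=O)CC[C@@](OCc1ccc(OC)cc1)(C(C)C)CC(OC)OC | intermediate
10 | (3R,8S)-3-(tert-butyldimethylsilyloxy)-8-isopropyl-10,10-dimethoxy-8-(4-methoxybenzyloxy)-2-methyldec-1-en-5-one | C=C(C)[C@H](O[Si](C)(C)C(C)(C)C)CC(=O)CC[C@@](OCc1ccc(OC)cc1)(C(C)C)CC(OC)OC | intermediate
11 | (3S,8R)-8-(tert-butyldimethylsilyloxy)-3-isopropyl-3-(4-methoxybenzyloxy)-9-methyl-6-oxodec-9-enal | C=C(C)[C@H](O[Si](C)(C)C(C)(C)C)CC(=O)CC[C@@](OCc1ccc(OC)cc1)(C(C)C)CC=O | intermediate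
12 | (5R)-2-[(2R)-2-(tert-butyldimethylsilyloxy)-3-methylbut-3-enyl]-5-isopropyl-5-(4-methoxybenzyloxy)cyclopent-1-ene-1-carbaldehyde | O=CC1=C(C[C@@H](O[Si](C)(C)C(C)(C)C)C(C)=C)CC[C@@]1(OCc1ccc(OC)cc1)C(C)C | intermediate
13 | trimethylsilyl enol ether of 14 (enol ether geometry not defined; C1 R, C4 R, C9 R) | C[Si](C)(C)OC=C1[C@](C[C@H](C(C)=C)O[Si](C)(C)C(C)(C)C)(C)CC[C@@]1(OCc1ccc(OC)cc1)C(C)C | intermediate
14 | (1R,2R,5R)-2-[(2R)-2-(tert-butyldimethylsilyloxy)-3-methylbut-3-enyl]-5-isopropyl-5-(4-methoxybenzyloxy)-2-methylcyclopentane-1-carbaldehyde | O=C[C@@H]1[C@](C[C@H](C(C)=C)O[Si](C)(C)C(C)(C)C)(C)CC[C@@]1(OCc1ccc(OC)cc1)C(C)C | intermediate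
15 | (1R,2R,5R)-2-[(2R)-2-(tert-butyldimethylsilyloxy)-3-methylbut-3-enyl]-5-hydroxy-5-isopropyl-2-methylcyclopentane-1-carbaldehyde | O=C[C@@H]1[C@](C[C@H](C(C)=C)O[Si](C)(C)C(C)(C)C)(C)CC[C@@]1(O)C(C)C | intermediate
16 | (1S)-1-[(1S,2R,5R)-2-[(2R)-2-(tert-butyldimethylsilyloxy)-3-methylbut-3-enyl]-5-hydroxy-5-isopropyl-2-methylcyclopentyl]prop-2-en-1-ol | O[C@@H](C=C)[C@@H]1[C@](C[C@H](C(C)=C)O[Si](C)(C)C(C)(C)C)(C)CC[C@@]1(O)C(C)C | intermediate
17 | vanillic acid (4-hydroxy-3-methoxybenzoic acid) | COc1cc(C(=O)O)ccc1O | starting material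
18 | tert-butyldimethylsilyl 4-(tert-butyldimethylsilyloxy)-3-methoxybenzoate | COc1cc(C(=O)O[Si](C)(C)C(C)(C)C)ccc1O[Si](C)(C)C(C)(C)C | intermediate
19 | 4-(tert-butyldimethylsilyloxy)-3-methoxybenzoic acid | COc1cc(C(=O)O)ccc1O[Si](C)(C)C(C)(C)C | intermediate
20 | 4-(tert-butyldimethylsilyloxy)-3-methoxybenzoic 2,4,6-trichlorobenzoic anhydride | COc1cc(C(=O)OC(=O)c2c(Cl)cc(Cl)cc2Cl)ccc1O[Si](C)(C)C(C)(C)C | intermediate
21 | (1S)-1-[(1S,2R,5R)-2-[(2R)-2-(tert-butyldimethylsilyloxy)-3-methylbut-3-enyl]-5-hydroxy-5-isopropyl-2-methylcyclopentyl]prop-2-enyl 4-(tert-butyldimethylsilyloxy)-3-methoxybenzoate | COc1cc(C(=O)O[C@@H](C=C)[C@@H]2[C@](C[C@H](C(C)=C)O[Si](C)(C)C(C)(C)C)(C)CC[C@@]2(O)C(C)C)ccc1O[Si](C)(C)C(C)(C)C | intermediate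
22 | (1S)-1-[(1S,2R,5R)-5-hydroxy-2-[(2R)-2-hydroxy-3-methylbut-3-enyl]-5-isopropyl-2-methylcyclopentyl]prop-2-enyl 4-hydroxy-3-methoxybenzoate | COc1cc(C(=O)O[C@@H](C=C)[C@@H]2[C@](C[C@H](C(C)=C)O)(C)CC[C@@]2(O)C(C)C)ccc1O | intermediate
23 | (1R,4R,5S,6S,9R)-4,9-dihydroxydauc-7-en-6-yl 4-hydroxy-3-methoxybenzoate (daucane numbering; trans ring fusion) | COc1cc(C(=O)O[C@H]2C=C(C)[C@H](O)C[C@@]3(C)CC[C@@](O)(C(C)C)[C@H]23)ccc1O | target

Total step count: 12. Longest linear sequence: 11 steps (steps 1–8 and 10–12, from (S)-terpinen-4-ol); step 9 is a one-step side branch.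

Steps most likely to fail

1. Step 6. The 1,4-addition at the fully substituted β-carbon may be slow and lose out to 1,2-addition, facial discrimination between the isopropyl group and the ether oxygen at C4 may be insufficient, and the C4 ether may be eliminated during the base equilibration. The fallback sets out from enal 12 and returns at hydroxy aldehyde 15, installing the methyl group by hydroxyl-directed cyclopropanation and reductive ring opening instead of conjugate addition. DDQ (CH2Cl2/pH 7 buffer) would free the tertiary alcohol to give the hydroxy enal F1. Luche reduction (NaBH4, CeCl3·7H2O, MeOH) would give the allylic diol F2. Simmons–Smith cyclopropanation (Et2Zn, CH2I2, CH2Cl2) would deliver the methylene to the face of the tetrasubstituted olefin syn to the C4 hydroxyl and give the cyclopropane diol F3. Dess–Martin oxidation of the primary alcohol would give the cyclopropyl aldehyde F4. Dissolving-metal opening of the exocyclic cyclopropane bond (Li, NH3, THF, −78 °C; NH4Cl), followed by brief DBU equilibration at C5, would unveil the C15 methyl group cis to the C4 hydroxyl and give 15.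

2. Step 12. Closure onto the hindered 1,1-disubstituted olefin may be slow, so that intermolecular metathesis of the vinyl group or ruthenium hydride isomerization of the allylic alcohol takes over. The fallback sets out from diol 16 and returns at target 23, closing the ring before the acyl group is introduced. Ring-closing metathesis with the same ruthenium carbene would be run on 16, where the free C6 allylic hydroxyl activates the vinyl group and no aroyl group crowds it, to give the bicyclic diol F5. Yamaguchi esterification with acid 19 (through mixed anhydride 20) would give the bis-silyl ester F6, and TBAF/AcOH would give 23.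

3. Step 8. Chelation may be incomplete, giving poor facial selectivity at C6, and the Grignard reagent may enolize the hindered aldehyde. The fallback sets out from hydroxy aldehyde 15 and returns at diol 16, setting C6 by catalyst-controlled reduction instead of chelate-controlled C–C bond formation. The mixture of 16 and its C6 epimer F7 from an unselective addition would be oxidised with MnO2 to the vinyl ketone F8. Corey–Bakshi–Shibata reduction ((R)-B-methyl oxazaborolidine, catecholborane, toluene, −78 °C; alkenyl as the small group) would then give 16.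

Further compounds
F1 | step 6 | (5R)-2-[(2R)-2-(tert-butyldimethylsilyloxy)-3-methylbut-3-enyl]-5-hydroxy-5-isopropylcyclopent-1-ene-1-carbaldehyde | O=CC1=C(C[C@@H](O[Si](C)(C)C(C)(C)C)C(C)=C)CC[C@@]1(O)C(C)C
F2 | step 6 | (1R)-3-[(2R)-2-(tert-butyldimethylsilyloxy)-3-methylbut-3-enyl]-2-(hydroxymethyl)-1-isopropylcyclopent-2-en-1-ol | OCC1=C(C[C@@H](O[Si](C)(C)C(C)(C)C)C(C)=C)CC[C@@]1(O)C(C)C
F3 | step 6 | cyclopropane diol from F2, methylene bridging C5 and C1 on the face of the C4 hydroxyl (bicyclo[3.1.0]hexane; C4 R, C9 R) | OC[C@@]12C[C@]1(C[C@@H](O[Si](C)(C)C(C)(C)C)C(C)=C)CC[C@@]2(O)C(C)C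
F4 | step 6 | cyclopropyl aldehyde from F3 (C6 formyl on the C5 bridgehead; other centers as in F3) | O=C[C@@]12C[C@]1(C[C@@H](O[Si](C)(C)C(C)(C)C)C(C)=C)CC[C@@]2(O)C(C)C
F5 | step 12 | (1R,4R,5S,6S,9R)-9-(tert-butyldimethylsilyloxy)dauc-7-ene-4,6-diol | O[C@H]1C=C(C)[C@H](O[Si](C)(C)C(C)(C)C)C[C@@]2(C)CC[C@@](O)(C(C)C)[C@H]12
F6 | step 12 | (1R,4R,5S,6S,9R)-9-(tert-butyldimethylsilyloxy)-4-hydroxydauc-7-en-6-yl 4-(tert-butyldimethylsilyloxy)-3-methoxybenzoate | COc1cc(C(=O)O[C@H]2C=C(C)[C@H](O[Si](C)(C)C(C)(C)C)C[C@@]3(C)CC[C@@](O)(C(C)C)[C@H]23)ccc1O[Si](C)(C)C(C)(C)C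
F7 | step 8 | C6 epimer of 16, (1R)-1-[(1S,2R,5R)-2-[(2R)-2-(tert-butyldimethylsilyloxy)-3-methylbut-3-enyl]-5-hydroxy-5-isopropyl-2-methylcyclopentyl]prop-2-en-1-ol | O[C@H](C=C)[C@@H]1[C@](C[C@H](C(C)=C)O[Si](C)(C)C(C)(C)C)(C)CC[C@@]1(O)C(C)C
F8 | step 8 | vinyl ketone from 16 and F7 (C6 carbonyl; C1, C4, C5 and C9 as in 16) | O=C(C=C)[C@@H]1[C@](C[C@H](C(C)=C)O[Si](C)(C)C(C)(C)C)(C)CC[C@@]1(O)C(C)C
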